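**Retrosynthetic overview**
1. The 14‑membered carbocycle is opened at the C6=C7 E‑alkene (ring‑closing metathesis, last step); the C3–C4 epoxide comes from a reagent‑controlled Shi epoxidation one step earlier.
2. The cis α‑methylene‑γ‑lactone (C1–C14 bond, both stereocentres) comes from an indium‑mediated 2‑(methoxycarbonyl)allylation of west aldehyde 15 (C7–C14) with east allylic bromide 26 (C1–C6, C15–C17); this is the late union of two C11 fragments.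
3. West aldehyde 15: cross‑metathesis then hydrogenation joins a C11–C14 acetonide (Sharpless epoxidation of crotyl alcohol, vinyl‑cuprate opening) to a C7–C10 hydroxy tosylate (Sharpless epoxidation of methallyl alcohol); a sulfonium‑ylide homologation then makes the vinyl carbinol.
4. East bromide 26: Negishi carboalumination of pent‑1‑en‑4‑yne with ethylene oxide trapping, oxidation, vinylalumination with methyl propiolate, and allylic bromination with transposition.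
5. Ring order: five‑membered lactone (step 16), epoxide (step 18), 14‑membered ring (step 19).

Assumption: positions are numbered as in cembranes (C1 = ring CH bearing the lactone α‑carbon C15, C14 = lactone O–CH, C13 = CHOAc, C12 = CHMe, C8 = C(OH)Me, C6=C7 ring alkene, C3–C4 epoxide), and all named starting materials and reagents are taken as purchasable.

**Route**

Step 1
Reactants: 1 2‑methylprop‑2‑en‑1‑ol
Product: 3 [(2S)‑2‑methyloxiran‑2‑yl]methyl 4‑methylbenzenesulfonate, via (R)‑2‑methylglycidol 2 (not isolated)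
Conditions: Ti(OiPr)4 (5 mol %), D‑(−)‑diisopropyl tartrate (6 mol %), t‑BuOOH, 4 Å MS, CH2Cl2, −20 °C; then P(OMe)3; then TsCl, Et3N, DMAP (cat.), −10 °C
Reagents that add atoms: tert‑butyl hydroperoxide, CC(C)(C)OO; 4‑toluenesulfonyl chloride, Cc1ccc(cc1)S(=O)(=O)Cl
Why: Katsuki–Sharpless asymmetric epoxidation with the D‑tartrate gives (R)‑2 (the future C8 centre), and in‑situ sulfonylation of the primary hydroxyl traps the water‑soluble epoxy alcohol without touching the stereocentre (the descriptor becomes S only through CIP priorities).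

Step 2
Reactants: 3 [(2S)‑2‑methyloxiran‑2‑yl]methyl 4‑methylbenzenesulfonate
Product: 4 (2S)‑2‑hydroxy‑2‑methylpent‑4‑en‑1‑yl 4‑methylbenzenesulfonate
Conditions: CH2=CHMgBr (1.3 equiv), CuI (10 mol %), THF, −40 → −25 °C; aq. NH4Cl
Reagents that add atoms: vinylmagnesium bromide, C=C[Mg]Br
Why: Copper‑catalysed Grignard opening of the epoxide at its unsubstituted CH2 (SN2) is faster than sulfonate displacement at low temperature and leaves the quaternary stereocentre untouched.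

Step 3
Reactants: 5 (2E)‑but‑2‑en‑1‑ol
Product: 6 [(2S,3S)‑3‑methyloxiran‑2‑yl]methanol
Conditions: Ti(OiPr)4 (5 mol %), L‑(+)‑diethyl tartrate (6 mol %), t‑BuOOH, 4 Å MS, CH2Cl2, −20 °C; non‑aqueous work‑up, distillation
Reagents that add atoms: tert‑butyl hydroperoxide, CC(C)(C)OO
Why: Katsuki–Sharpless asymmetric epoxidation; the L‑tartrate gives the (2S,3S)‑epoxide from an E‑allylic alcohol, fixing the future C13 oxygen and, after inversion in step 4, C12.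

Step 4
Reactants: 6 [(2S,3S)‑3‑methyloxiran‑2‑yl]methanol
Product: 7 (2R,3S)‑3‑methylpent‑4‑ene‑1,2‑diol
Conditions: CH2=CHMgBr (3.5 equiv), CuI (15 mol %), THF/Et2O, −25 → 0 °C; aq. NH4Cl
Reagents that add atoms: vinylmagnesium bromide, C=C[Mg]Br
Why: CuI‑catalysed Grignard opening of the trans‑epoxy alcohol at C3 (the carbon remote from the inductively deactivating hydroxymethyl) with inversion places the C12 methyl syn to the C13 hydroxyl; the minor 1,3‑diol is removed after step 5.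

Step 5
Reactants: 7 (2R,3S)‑3‑methylpent‑4‑ene‑1,2‑diol
Product: 8 (4R)‑4‑[(2S)‑but‑3‑en‑2‑yl]‑2,2‑dimethyl‑1,3‑dioxolane
Conditions: 2,2‑dimethoxypropane, PPTS (cat.), CH2Cl2, rt
Reagents that add atoms: 2,2‑dimethoxypropane, COC(C)(C)OC
Why: Acid‑catalysed transacetalisation protects the 1,2‑diol as its five‑membered acetonide.

Step 6
Reactants: 8 (4R)‑4‑[(2S)‑but‑3‑en‑2‑yl]‑2,2‑dimethyl‑1,3‑dioxolane; 4 (2S)‑2‑hydroxy‑2‑methylpent‑4‑en‑1‑yl 4‑methylbenzenesulfonate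
Product: 9 (2S,4E,6S)‑6‑[(4R)‑2,2‑dimethyl‑1,3‑dioxolan‑4‑yl]‑2‑hydroxy‑2‑methylhept‑4‑en‑1‑yl 4‑methylbenzenesulfonate
Conditions: 4 (2.5 equiv), second‑generation Hoveyda–Grubbs catalyst RuCl2(=CH‑C6H4‑2‑OiPr)(H2IMes) (5 mol %), CH2Cl2, 40 °C
Reagents that add atoms: none
Why: Olefin cross‑metathesis between the allylically branched alkene 8 (slow to homodimerise) and an excess of the unhindered alkene 4 forms the C10–C11 bond; the E/Z ratio is irrelevant because the alkene is reduced next.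

Step 7
Reactants: 9 (2S,4E,6S)‑6‑[(4R)‑2,2‑dimethyl‑1,3‑dioxolan‑4‑yl]‑2‑hydroxy‑2‑methylhept‑4‑en‑1‑yl 4‑methylbenzenesulfonate
Product: 10 (2S,6S)‑6‑[(4R)‑2,2‑dimethyl‑1,3‑dioxolan‑4‑yl]‑2‑hydroxy‑2‑methylheptyl 4‑methylbenzenesulfonate
Conditions: H2 (1 atm), Pd/C (10 wt % Pd), NaHCO3, EtOAc, rt
Reagents that add atoms: none
Why: Heterogeneous catalytic hydrogenation saturates the disubstituted alkene; the acetonide, sulfonate and tertiary alcohol are inert.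

Step 8
Reactants: 10 (2S,6S)‑6‑[(4R)‑2,2‑dimethyl‑1,3‑dioxolan‑4‑yl]‑2‑hydroxy‑2‑methylheptyl 4‑methylbenzenesulfonate
Product: 13 (3S,7S)‑7‑[(4R)‑2,2‑dimethyl‑1,3‑dioxolan‑4‑yl]‑3‑methyloct‑1‑en‑3‑ol, via terminal epoxide 11 (not isolated), via sulfonium betaine 12 (not isolated)
Conditions: Me3S+ I− (5 equiv), n‑BuLi (4.8 equiv), THF, −10 °C → rt
Reagents that add atoms: trimethylsulfonium iodide, C[S+](C)C.[I-]
Why: Base closes the β‑hydroxy sulfonate to the 2,2‑disubstituted epoxide (Williamson), dimethylsulfonium methylide opens it at CH2 and a further equivalent eliminates Me2S (Corey–Chaykovsky‑type one‑carbon homologation to the allylic alcohol), so the C8–O bond is never broken and its configuration is retained.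

Step 9
Reactants: 13 (3S,7S)‑7‑[(4R)‑2,2‑dimethyl‑1,3‑dioxolan‑4‑yl]‑3‑methyloct‑1‑en‑3‑ol
Product: 14 (2R,3S,7S)‑3,7‑dimethylnon‑8‑ene‑1,2,7‑triol
Conditions: PPTS (20 mol %), MeOH, 40 °C
Reagents that add atoms: none
Why: Acid‑catalysed transacetalisation removes the acetonide under conditions too mild to ionise the tertiary allylic alcohol.

Step 10
Reactants: 14 (2R,3S,7S)‑3,7‑dimethylnon‑8‑ene‑1,2,7‑triol
Product: 15 (2R,3S,7S)‑2,7‑dihydroxy‑3,7‑dimethylnon‑8‑enal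
Conditions: TEMPO (15 mol %), PhI(OAc)2 (1.1 equiv), CH2Cl2, 0 °C → rt; used crude at once
Reagents that add atoms: none
Why: Oxoammonium (TEMPO) oxidation is selective for the primary over the secondary and tertiary hydroxyls and stops at the aldehyde in anhydrous medium.

Step 11
Reactants: 16 3‑bromoprop‑1‑ene
Product: 17 pent‑1‑en‑4‑yne
Conditions: HC≡CMgBr (1.3 equiv), CuCl (5 mol %), THF, 0 → 40 °C; aqueous washes, distillation
Reagents that add atoms: ethynylmagnesium bromide, C#C[Mg]Br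
Why: Copper‑catalysed coupling of an allylic bromide with an alkynyl Grignard reagent gives the skipped enyne.

Step 12
Reactants: 17 pent‑1‑en‑4‑yne
Product: 20 (3E)‑4‑methylhepta‑3,6‑dien‑1‑ol, via alkenylalane 18 (not isolated), via lithium alanate 19 (not isolated)
Conditions: AlMe3 (2 equiv), Cp2ZrCl2 (0.2 equiv), CH2Cl2, 0 °C → rt; then n‑BuLi, THF, −78 °C; ethylene oxide, −78 → 0 °C; aq. potassium sodium tartrate (KNaC4H4O6)
Reagents that add atoms: trimethylaluminium, C[Al](C)C; ethylene oxide, C1CO1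
Why: Negishi zirconium‑catalysed carboalumination adds Me–Al syn across the alkyne (methyl to the internal carbon), fixing the E trisubstituted alkene, and the derived alanate opens ethylene oxide with retention at the alkenyl carbon.

Step 13
Reactants: 20 (3E)‑4‑methylhepta‑3,6‑dien‑1‑ol
Product: 21 (3E)‑4‑methylhepta‑3,6‑dienal
Conditions: Dess–Martin periodinane, NaHCO3, CH2Cl2, 0 °C; used crude at once
Reagents that add atoms: none
Why: Dess–Martin oxidation under buffered, non‑basic conditions gives the β,γ‑unsaturated aldehyde without migration of the alkene into conjugation.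

Step 14
Reactants: 21 (3E)‑4‑methylhepta‑3,6‑dienal; 22 methyl prop‑2‑ynoate
Product: 24 methyl (5E)‑3‑hydroxy‑6‑methyl‑2‑methylidenenona‑5,8‑dienoate, via vinylalane 23 (not isolated)
Conditions: iBu2AlH, N‑methylmorpholine N‑oxide, THF, 0 °C; 22, 0 °C; then 21, 0 °C → rt
Reagents that add atoms: none
Why: Hydroalumination of the propiolate gives the α‑aluminio acrylate, which adds to the aldehyde at 0 °C (vinylalumination, a fast Morita–Baylis–Hillman equivalent) before the skipped dienal can isomerise; the new carbinol centre is destroyed in step 15, so it needs no control.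

Step 15
Reactants: 24 methyl (5E)‑3‑hydroxy‑6‑methyl‑2‑methylidenenona‑5,8‑dienoate
Product: 26 methyl (2Z,5E)‑2‑(bromomethyl)‑6‑methylnona‑2,5,8‑trienoate, via alkoxysulfonium bromide 25 (not isolated)
Conditions: NBS (1.3 equiv), Me2S (1.5 equiv), CH2Cl2, 0 °C; then 24, 0 °C → rt
Reagents that add atoms: N‑bromosuccinimide, O=C1CCC(=O)N1Br
Why: Corey–Kim‑type activation of the allylic alcohol as an alkoxysulfonium salt followed by SN2' attack of bromide gives the rearranged (2Z)‑2‑(bromomethyl)alk‑2‑enoate under neutral conditions.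

Step 16
Reactants: 15 (2R,3S,7S)‑2,7‑dihydroxy‑3,7‑dimethylnon‑8‑enal; 26 methyl (2Z,5E)‑2‑(bromomethyl)‑6‑methylnona‑2,5,8‑trienoate
Product: 29 (4S,5R)‑5‑[(1R,2S,6S)‑1,6‑dihydroxy‑2,6‑dimethyloct‑7‑en‑1‑yl]‑3‑methylidene‑4‑[(2E)‑3‑methylhexa‑2,5‑dien‑1‑yl]oxolan‑2‑one, via allylindium dibromide 27 (not isolated), via hydroxy ester 28 (not isolated)
Conditions: indium powder (In, 1.5 equiv), 26 (1.3 equiv), THF/H2O (1:1), rt; then PPTS (cat.), CH2Cl2, rt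
Reagents that add atoms: none
Why: Indium‑mediated Barbier 2‑(alkoxycarbonyl)allylation in water: trivalent indium chelates the free α‑hydroxyl and the carbonyl (Cram chelate) so attack occurs anti to the C12 branch (13,14‑syn diol, C14 R), the γ‑substituted allylindium reacts through a cyclic transition state to the syn adduct (C1 S), and lactonisation onto the C14 hydroxyl gives the cis‑disubstituted α‑methylene‑γ‑butyrolactone.

Step 17
Reactants: 29 (4S,5R)‑5‑[(1R,2S,6S)‑1,6‑dihydroxy‑2,6‑dimethyloct‑7‑en‑1‑yl]‑3‑methylidene‑4‑[(2E)‑3‑methylhexa‑2,5‑dien‑1‑yl]oxolan‑2‑one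
Product: 30 (1R,2S,6S)‑6‑hydroxy‑2,6‑dimethyl‑1‑{(2R,3S)‑4‑methylidene‑3‑[(2E)‑3‑methylhexa‑2,5‑dien‑1‑yl]‑5‑oxooxolan‑2‑yl}oct‑7‑en‑1‑yl acetate
Conditions: Ac2O, pyridine, DMAP (cat.), CH2Cl2, 0 °C → rt
Reagents that add atoms: acetic anhydride, CC(=O)OC(C)=O
Why: Acylation takes the secondary C13 hydroxyl, while the tertiary allylic C8 hydroxyl is too hindered to react under these conditions.

Step 18
Reactants: 30 (1R,2S,6S)‑6‑hydroxy‑2,6‑dimethyl‑1‑{(2R,3S)‑4‑methylidene‑3‑[(2E)‑3‑methylhexa‑2,5‑dien‑1‑yl]‑5‑oxooxolan‑2‑yl}oct‑7‑en‑1‑yl acetate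
Product: 31 (1R,2S,6S)‑6‑hydroxy‑2,6‑dimethyl‑1‑[(2R,3S)‑4‑methylidene‑3‑{[(2R,3R)‑3‑methyl‑3‑(prop‑2‑en‑1‑yl)oxiran‑2‑yl]methyl}‑5‑oxooxolan‑2‑yl]oct‑7‑en‑1‑yl acetate
Conditions: Shi ketone (1,2:4,5‑di‑O‑isopropylidene‑β‑D‑erythro‑2,3‑hexodiulo‑2,6‑pyranose, from D‑fructose, 0.5 equiv), Oxone (2KHSO5·KHSO4·K2SO4), K2CO3, Bu4NHSO4, MeCN/dimethoxymethane/aq. Na2B4O7 buffer, 0 °C
Reagents that add atoms: Oxone (potassium peroxymonosulfate), [K+].[O-]S(=O)(=O)OO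
Why: Shi asymmetric epoxidation: the D‑fructose‑derived dioxirane epoxidises the electron‑rich E trisubstituted alkene through a spiro transition state to the (3R,4R)‑epoxide under reagent control, while the monosubstituted alkenes and the electron‑poor methylene lactone do not react.

Step 19
Reactants: 31 (1R,2S,6S)‑6‑hydroxy‑2,6‑dimethyl‑1‑[(2R,3S)‑4‑methylidene‑3‑{[(2R,3R)‑3‑methyl‑3‑(prop‑2‑en‑1‑yl)oxiran‑2‑yl]methyl}‑5‑oxooxolan‑2‑yl]oct‑7‑en‑1‑yl acetate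
Product: 32 (1S,3R,4R,6E,8S,12S,13R,14R)‑13‑acetoxy‑3,4‑epoxy‑8‑hydroxycembra‑6,15(17)‑dien‑16,14‑olide (CNP0202356.4)
Conditions: second‑generation Grubbs catalyst RuCl2(=CHPh)(H2IMes)(PCy3) (10 mol %), 1,4‑benzoquinone (20 mol %), CH2Cl2 (0.5 mM), 40 °C
Reagents that add atoms: none
Why: Ring‑closing olefin metathesis closes the 14‑membered ring, the new disubstituted alkene beside the quaternary carbinol forming E under thermodynamic control, while the trans‑epoxide geometrically blocks the competing seven‑membered closure onto the methylene lactone.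

**Compound list**
1 | 2‑methylprop‑2‑en‑1‑ol (methallyl alcohol) | CC(=C)CO | starting material
2 | [(2R)‑2‑methyloxiran‑2‑yl]methanol ((R)‑2‑methylglycidol) | C1[C@](C)(O1)CO | intermediate (not isolated)
3 | [(2S)‑2‑methyloxiran‑2‑yl]methyl 4‑methylbenzenesulfonate | C1[C@](C)(O1)COS(=O)(=O)c2ccc(C)cc2 | intermediate
4 | (2S)‑2‑hydroxy‑2‑methylpent‑4‑en‑1‑yl 4‑methylbenzenesulfonate | C=CC[C@](C)(O)COS(=O)(=O)c1ccc(C)cc1 | intermediate
5 | (2E)‑but‑2‑en‑1‑ol (crotyl alcohol) | C/C=C/CO | starting material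
6 | [(2S,3S)‑3‑methyloxiran‑2‑yl]methanol | C[C@@H]1O[C@H]1CO | intermediate
7 | (2R,3S)‑3‑methylpent‑4‑ene‑1,2‑diol | OC[C@H](O)[C@@H](C)C=C | intermediate
8 | (4R)‑4‑[(2S)‑but‑3‑en‑2‑yl]‑2,2‑dimethyl‑1,3‑dioxolane | CC1(C)OC[C@@H]([C@@H](C)C=C)O1 | intermediate
9 | (2S,4E,6S)‑6‑[(4R)‑2,2‑dimethyl‑1,3‑dioxolan‑4‑yl]‑2‑hydroxy‑2‑methylhept‑4‑en‑1‑yl 4‑methylbenzenesulfonate (E isomer drawn; E/Z mixture carried on) | CC1(C)OC[C@@H]([C@@H](C)/C=C/C[C@](C)(O)COS(=O)(=O)c2ccc(C)cc2)O1 | intermediate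
10 | (2S,6S)‑6‑[(4R)‑2,2‑dimethyl‑1,3‑dioxolan‑4‑yl]‑2‑hydroxy‑2‑methylheptyl 4‑methylbenzenesulfonate | CC1(C)OC[C@@H]([C@@H](C)CCC[C@](C)(O)COS(=O)(=O)c2ccc(C)cc2)O1 | intermediate
11 | (4R)‑2,2‑dimethyl‑4‑{(2S)‑5‑[(2S)‑2‑methyloxiran‑2‑yl]pentan‑2‑yl}‑1,3‑dioxolane | CC1(C)OC[C@@H]([C@@H](C)CCC[C@@]2(C)CO2)O1 | intermediate (not isolated)
12 | (3S,7S)‑7‑[(4R)‑2,2‑dimethyl‑1,3‑dioxolan‑4‑yl]‑1‑(dimethylsulfaniumyl)‑3‑methyloctan‑3‑olate | CC1(C)OC[C@@H]([C@@H](C)CCC[C@](C)([O-])CC[S+](C)C)O1 | intermediate (not isolated)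
13 | (3S,7S)‑7‑[(4R)‑2,2‑dimethyl‑1,3‑dioxolan‑4‑yl]‑3‑methyloct‑1‑en‑3‑ol | CC1(C)OC[C@@H]([C@@H](C)CCC[C@](C)(O)C=C)O1 | intermediate
14 | (2R,3S,7S)‑3,7‑dimethylnon‑8‑ene‑1,2,7‑triol | OC[C@H](O)[C@@H](C)CCC[C@](C)(O)C=C | intermediate
15 | (2R,3S,7S)‑2,7‑dihydroxy‑3,7‑dimethylnon‑8‑enal | O=C[C@H](O)[C@@H](C)CCC[C@](C)(O)C=C | intermediate
16 | 3‑bromoprop‑1‑ene (allyl bromide) | C=CCBr | starting material
17 | pent‑1‑en‑4‑yne | C=CCC#C | intermediate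
18 | dimethyl[(1E)‑2‑methylpenta‑1,4‑dien‑1‑yl]alumane | C[Al](C)/C=C(\C)CC=C | intermediate (not isolated)
19 | lithium butyl(dimethyl)[(1E)‑2‑methylpenta‑1,4‑dien‑1‑yl]aluminate | [Li+].CCCC[Al-](C)(C)/C=C(\C)CC=C | intermediate (not isolated)
20 | (3E)‑4‑methylhepta‑3,6‑dien‑1‑ol | OCC/C=C(\C)CC=C | intermediate
21 | (3E)‑4‑methylhepta‑3,6‑dienal | O=CC/C=C(\C)CC=C | intermediate
22 | methyl prop‑2‑ynoate (methyl propiolate) | C#CC(=O)OC | starting material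
23 | methyl 2‑[bis(2‑methylpropyl)alumanyl]prop‑2‑enoate | COC(=O)C(=C)[Al](CC(C)C)CC(C)C | intermediate (not isolated)
24 | methyl (5E)‑3‑hydroxy‑6‑methyl‑2‑methylidenenona‑5,8‑dienoate (racemic at C3) | COC(=O)C(=C)C(O)C/C=C(\C)CC=C | intermediate
25 | {[(5E)‑2‑(methoxycarbonyl)‑6‑methylnona‑1,5,8‑trien‑3‑yl]oxy}dimethylsulfonium bromide | COC(=O)C(=C)C(O[S+](C)C)C/C=C(\C)CC=C.[Br-] | intermediate (not isolated)
26 | methyl (2Z,5E)‑2‑(bromomethyl)‑6‑methylnona‑2,5,8‑trienoate | C=CC/C(C)=C/C/C=C(\CBr)C(=O)OC | intermediate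
27 | methyl (2Z,5E)‑2‑[(dibromoindiganyl)methyl]‑6‑methylnona‑2,5,8‑trienoate (simplest formulation of the allylindium reagent) | C=CC/C(C)=C/C/C=C(\C[In](Br)Br)C(=O)OC | intermediate (not isolated)
28 | methyl (3S,4R,5R,6S,10S)‑4,5,10‑trihydroxy‑6,10‑dimethyl‑2‑methylidene‑3‑[(2E)‑3‑methylhexa‑2,5‑dien‑1‑yl]dodec‑11‑enoate | COC(=O)C(=C)[C@H](C/C=C(\C)CC=C)[C@@H](O)[C@H](O)[C@@H](C)CCC[C@](C)(O)C=C | intermediate (not isolated)
29 | (4S,5R)‑5‑[(1R,2S,6S)‑1,6‑dihydroxy‑2,6‑dimethyloct‑7‑en‑1‑yl]‑3‑methylidene‑4‑[(2E)‑3‑methylhexa‑2,5‑dien‑1‑yl]oxolan‑2‑one | C=C1C(=O)O[C@@H]([C@H](O)[C@@H](C)CCC[C@](C)(O)C=C)[C@H]1C/C=C(\C)CC=C | intermediate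
30 | (1R,2S,6S)‑6‑hydroxy‑2,6‑dimethyl‑1‑{(2R,3S)‑4‑methylidene‑3‑[(2E)‑3‑methylhexa‑2,5‑dien‑1‑yl]‑5‑oxooxolan‑2‑yl}oct‑7‑en‑1‑yl acetate | C=C1C(=O)O[C@@H]([C@H](OC(C)=O)[C@@H](C)CCC[C@](C)(O)C=C)[C@H]1C/C=C(\C)CC=C | intermediate
31 | (1R,2S,6S)‑6‑hydroxy‑2,6‑dimethyl‑1‑[(2R,3S)‑4‑methylidene‑3‑{[(2R,3R)‑3‑methyl‑3‑(prop‑2‑en‑1‑yl)oxiran‑2‑yl]methyl}‑5‑oxooxolan‑2‑yl]oct‑7‑en‑1‑yl acetate | C=C1C(=O)O[C@@H]([C@H](OC(C)=O)[C@@H](C)CCC[C@](C)(O)C=C)[C@H]1C[C@H]2O[C@]2(C)CC=C | intermediate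
32 | (1S,3R,4R,6E,8S,12S,13R,14R)‑13‑acetoxy‑3,4‑epoxy‑8‑hydroxycembra‑6,15(17)‑dien‑16,14‑olide (CNP0202356.4) | C=C1C(=O)O[C@H]2[C@H](OC(C)=O)[C@@H](C)CCC[C@](C)(O)/C=C/C[C@@]3(C)O[C@@H]3C[C@@H]12 | target

**Step count and weak points**
Total step count: 19 (steps 1–2 C7–C10 piece, 3–10 west aldehyde, 11–15 east bromide, 16–19 union and endgame).
Longest linear sequence: 12 steps (5 → 6 → 7 → 8 → 9 → 10 → 13 → 14 → 15 → 29 → 30 → 31 → 32; steps 3–10 and 16–19).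

Step 10 (oxidation to the free α‑hydroxy aldehyde): glycol cleavage by the iodine oxidant, over‑oxidation or dimerisation of 15 may erode the yield. Fallback through the acid oxidation level: setting out from triol 14, TEMPO (cat.)/NaOCl (cat.)/NaClO2 in MeCN–phosphate buffer gives (2R,3S,7S)‑2,7‑dihydroxy‑3,7‑dimethylnon‑8‑enoic acid F1, TMSCHN2 in MeOH/toluene gives methyl (2R,3S,7S)‑2,7‑dihydroxy‑3,7‑dimethylnon‑8‑enoate F2, and iBu2AlH (3.2 equiv, CH2Cl2, −78 °C, the α‑alkoxide holding the aluminium hemiacetal as a chelate) releases aldehyde 15 on work‑up, where the route is rejoined.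

Step 16 (fragment union): chelation control at C14, the syn selectivity at C1 and γ‑ versus δ‑lactonisation may all be imperfect in water. Fallback by Lewis‑acid chelation in an organic solvent with a protected C13 oxygen: setting out from triol 14, 4‑methoxybenzaldehyde dimethyl acetal/PPTS gives (3S,7S)‑7‑[(4R)‑2‑(4‑methoxyphenyl)‑1,3‑dioxolan‑4‑yl]‑3‑methyloct‑1‑en‑3‑ol F3, iBu2AlH opens the acetal at the less hindered oxygen to (2R,3S,7S)‑2‑[(4‑methoxyphenyl)methoxy]‑3,7‑dimethylnon‑8‑ene‑1,7‑diol F4, and Dess–Martin oxidation gives (2R,3S,7S)‑7‑hydroxy‑2‑[(4‑methoxyphenyl)methoxy]‑3,7‑dimethylnon‑8‑enal F5. Bromide 26 is converted with Bu3SnLi/CuBr·SMe2 into methyl (2Z,5E)‑6‑methyl‑2‑[(tributylstannyl)methyl]nona‑2,5,8‑trienoate F6. With MgBr2·OEt2 in CH2Cl2 at −25 °C the ether and aldehyde oxygens of F5 are chelated and F6 adds (Keck allylstannane addition) to give methyl (3S,4R,5R,6S,10S)‑4,10‑dihydroxy‑5‑[(4‑methoxyphenyl)methoxy]‑6,10‑dimethyl‑2‑methylidene‑3‑[(2E)‑3‑methylhexa‑2,5‑dien‑1‑yl]dodec‑11‑enoate F7. PPTS closes F7 to (4S,5R)‑5‑{(1R,2S,6S)‑6‑hydroxy‑1‑[(4‑methoxyphenyl)methoxy]‑2,6‑dimethyloct‑7‑en‑1‑yl}‑3‑methylidene‑4‑[(2E)‑3‑methylhexa‑2,5‑dien‑1‑yl]oxolan‑2‑one F8, in which only the C14 oxygen can lactonise; DDQ in CH2Cl2/pH 7 buffer removes the ether and the route is rejoined at lactone diol 29.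

Step 19 (macrocyclisation): oligomerisation, an E/Z mixture or an unproductive conformation of the epoxide‑bearing chain may defeat ring closure. Fallback by closing the ring before the epoxide is present: setting out from acetate 30, the second‑generation Grubbs catalyst RuCl2(=CHPh)(H2IMes)(PCy3) at high dilution gives (1S,3E,6E,8S,12S,13R,14R)‑13‑acetoxy‑8‑hydroxycembra‑3,6,15(17)‑trien‑16,14‑olide F9, and Shi epoxidation as in step 18 (the trisubstituted C3=C4 alkene is more electron‑rich and less hindered than the C6=C7 alkene beside the quaternary carbinol) then gives target 32 directly.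

**Further compounds**
F1 | step 10 | (2R,3S,7S)‑2,7‑dihydroxy‑3,7‑dimethylnon‑8‑enoic acid | OC(=O)[C@H](O)[C@@H](C)CCC[C@](C)(O)C=C
F2 | step 10 | methyl (2R,3S,7S)‑2,7‑dihydroxy‑3,7‑dimethylnon‑8‑enoate | COC(=O)[C@H](O)[C@@H](C)CCC[C@](C)(O)C=C
F3 | step 16 | (3S,7S)‑7‑[(4R)‑2‑(4‑methoxyphenyl)‑1,3‑dioxolan‑4‑yl]‑3‑methyloct‑1‑en‑3‑ol | COc1ccc(cc1)C1OC[C@@H]([C@@H](C)CCC[C@](C)(O)C=C)O1
F4 | step 16 | (2R,3S,7S)‑2‑[(4‑methoxyphenyl)methoxy]‑3,7‑dimethylnon‑8‑ene‑1,7‑diol | OC[C@H](OCc1ccc(OC)cc1)[C@@H](C)CCC[C@](C)(O)C=C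
F5 | step 16 | (2R,3S,7S)‑7‑hydroxy‑2‑[(4‑methoxyphenyl)methoxy]‑3,7‑dimethylnon‑8‑enal | O=C[C@H](OCc1ccc(OC)cc1)[C@@H](C)CCC[C@](C)(O)C=C
F6 | step 16 | methyl (2Z,5E)‑6‑methyl‑2‑[(tributylstannyl)methyl]nona‑2,5,8‑trienoate | C=CC/C(C)=C/C/C=C(\C[Sn](CCCC)(CCCC)CCCC)C(=O)OC
F7 | step 16 | methyl (3S,4R,5R,6S,10S)‑4,10‑dihydroxy‑5‑[(4‑methoxyphenyl)methoxy]‑6,10‑dimethyl‑2‑methylidene‑3‑[(2E)‑3‑methylhexa‑2,5‑dien‑1‑yl]dodec‑11‑enoate | COC(=O)C(=C)[C@H](C/C=C(\C)CC=C)[C@@H](O)[C@H](OCc1ccc(OC)cc1)[C@@H](C)CCC[C@](C)(O)C=C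
F8 | step 16 | (4S,5R)‑5‑{(1R,2S,6S)‑6‑hydroxy‑1‑[(4‑methoxyphenyl)methoxy]‑2,6‑dimethyloct‑7‑en‑1‑yl}‑3‑methylidene‑4‑[(2E)‑3‑methylhexa‑2,5‑dien‑1‑yl]oxolan‑2‑one | C=C1C(=O)O[C@@H]([C@H](OCc2ccc(OC)cc2)[C@@H](C)CCC[C@](C)(O)C=C)[C@H]1C/C=C(\C)CC=C
F9 | step 19 | (1S,3E,6E,8S,12S,13R,14R)‑13‑acetoxy‑8‑hydroxycembra‑3,6,15(17)‑trien‑16,14‑olide | C=C1C(=O)O[C@H]2[C@H](OC(C)=O)[C@@H](C)CCC[C@](C)(O)/C=C/C/C(C)=C/C[C@@H]12
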